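The oxolane is disconnected at O1–C5 and C5–C4 together with the C–O bond of the exocyclic carbinol. The plan rests on one feature: ring carbon C5 carries only hydrogens and lies between O1 and C4, and C4 bears the aryl(hydroxy)methyl group, so C5 can come from formaldehyde, C4 and the carbinol carbon from a styrene, and the hydroxyl from water. In step 9 a formaldehyde-derived oxocarbenium ion tethered through O1 is attacked by the styrene carbon next to C3 and water caps the benzylic position, which closes the ring and sets C4 and the carbinol centre. The precursor is the (R,E)-2-(arylmethyl)-4-arylbut-3-en-1-ol with both syringyl phenols as pivalates, made by an Evans alkylation.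

Key step: step 9

Remark: the oxolane is numbered O1, C2, C3 (arylmethyl), C4 (carbinol arm), C5, and the target is read as (3R,4R) with an (S) carbinol, i.e. a 3,4-trans ring; paraformaldehyde is the source of formaldehyde, and both phenols are acylated before the fragments are joined so that no step must distinguish two hindered phenols from the primary alcohol.

Step 1
Reactants: 1 4-bromo-2,6-dimethoxyphenol
Product: 2 4-bromo-2,6-dimethoxyphenyl pivalate
Conditions: PivCl, Et3N, 4-(dimethylamino)pyridine (cat.), CH2Cl2, 0 °C to rt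
Reagents that add atoms: pivaloyl chloride, CC(C)(C)C(=O)Cl
Why: Esterification of the phenol by acyl transfer under nucleophilic catalysis; the aryl bromide is inert, and masking the phenol removes the phenoxide that would slow oxidative addition in step 2.

Step 2
Reactants: 2 4-bromo-2,6-dimethoxyphenyl pivalate; 3 but-3-enoic acid
Product: 4 (E)-4-[3,5-dimethoxy-4-(pivaloyloxy)phenyl]but-3-enoic acid
Conditions: Pd(OAc)2 (cat.), P(o-tol)3, Et3N, MeCN, 85 °C; then aq. HCl
Reagents that add atoms: none
Why: Mizoroki–Heck reaction, in which the arylpalladium bromide adds its aryl group to the terminal alkene carbon of 3 and syn β-hydride elimination from the new benzylic CH2 gives the arene-conjugated E-alkene, the usual outcome with but-3-enoic acid; the hindered aryl pivalate tolerates Et3N at this temperature.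

Step 3
Reactants: 4 (E)-4-[3,5-dimethoxy-4-(pivaloyloxy)phenyl]but-3-enoic acid; 5 (R)-4-benzyloxazolidin-2-one
Product: 7 (R)-4-benzyl-3-{(E)-4-[3,5-dimethoxy-4-(pivaloyloxy)phenyl]but-3-enoyl}oxazolidin-2-one, via mixed pivalic anhydride 6 (not isolated)
Conditions: PivCl, Et3N, THF, −20 °C; then LiCl, 5, −20 °C to rt
Reagents that add atoms: none
Why: One-pot N-acylation of an oxazolidinone through a mixed anhydride with LiCl/Et3N activation, in which the auxiliary attacks the less hindered butenoyl carbonyl of 6; no strong base is present, and the alkene stays conjugated with the arene, its more stable position.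

Step 4
Reactants: 8 syringaldehyde (4-hydroxy-3,5-dimethoxybenzaldehyde)
Product: 9 4-formyl-2,6-dimethoxyphenyl pivalate
Conditions: PivCl, Et3N, 4-(dimethylamino)pyridine (cat.), CH2Cl2, 0 °C to rt
Reagents that add atoms: pivaloyl chloride, CC(C)(C)C(=O)Cl
Why: Esterification of the phenol by catalysed acyl transfer; the aldehyde does not react with the acid chloride under these conditions.

Step 5
Reactants: 9 4-formyl-2,6-dimethoxyphenyl pivalate
Product: 10 4-(hydroxymethyl)-2,6-dimethoxyphenyl pivalate
Conditions: NaBH4, THF–MeOH (10:1), 0 °C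
Reagents that add atoms: none
Why: Borohydride reduction of an aromatic aldehyde, which is far faster at 0 °C than any attack on the hindered aryl pivalate.

Step 6
Reactants: 10 4-(hydroxymethyl)-2,6-dimethoxyphenyl pivalate
Product: 11 4-(bromomethyl)-2,6-dimethoxyphenyl pivalate
Conditions: PBr3, CH2Cl2, 0 °C
Reagents that add atoms: phosphorus tribromide, BrP(Br)Br
Why: Conversion of a benzylic alcohol into the bromide through a phosphite ester and SN2 displacement by bromide; with the phenol acylated the ring cannot expel bromide as a quinone methide, so 11 should be a stable alkylating agent.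

Step 7
Reactants: 7 (R)-4-benzyl-3-{(E)-4-[3,5-dimethoxy-4-(pivaloyloxy)phenyl]but-3-enoyl}oxazolidin-2-one; 11 4-(bromomethyl)-2,6-dimethoxyphenyl pivalate
Product: 13 (R)-4-benzyl-3-{(2R,3E)-2-[(3,5-dimethoxy-4-pivaloyloxyphenyl)methyl]-4-(3,5-dimethoxy-4-pivaloyloxyphenyl)but-3-enoyl}oxazolidin-2-one, via sodium dienolate 12 (not isolated)
Conditions: NaN(SiMe3)2, THF, −78 °C; then 11, −78 to −40 °C; AcOH quench at −78 °C
Reagents that add atoms: none
Why: Evans asymmetric alkylation, in which the sodium-chelated Z(O)-dienolate 12 reacts with the benzylic bromide at its α-carbon (the kinetic site of dienolate alkylation, which leaves the styrene untouched) on the face opposite the benzyl group of the auxiliary and so sets the new centre as (R); the aryl pivalates have no α-hydrogen and are too hindered to be attacked at −78 °C.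

Step 8
Reactants: 13 (R)-4-benzyl-3-{(2R,3E)-2-[(3,5-dimethoxy-4-pivaloyloxyphenyl)methyl]-4-(3,5-dimethoxy-4-pivaloyloxyphenyl)but-3-enoyl}oxazolidin-2-one
Product: 14 (R,E)-2-[(3,5-dimethoxy-4-pivaloyloxyphenyl)methyl]-4-(3,5-dimethoxy-4-pivaloyloxyphenyl)but-3-en-1-ol
Conditions: LiBH4, MeOH (1 equiv), THF, 0 °C
Reagents that add atoms: none
Why: Reductive removal of the Evans auxiliary by hydride attack on the activated exocyclic imide carbonyl, under conditions too weakly basic to epimerise the allylic centre and too mild at 0 °C to reduce the doubly hindered aryl pivalates.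

Step 9
Reactants: 14 (R,E)-2-[(3,5-dimethoxy-4-pivaloyloxyphenyl)methyl]-4-(3,5-dimethoxy-4-pivaloyloxyphenyl)but-3-en-1-ol; 15 formaldehyde (charged as paraformaldehyde)
Product: 18 (S)-[3,5-dimethoxy-4-(pivaloyloxy)phenyl]{(3R,4R)-4-[(3,5-dimethoxy-4-pivaloyloxyphenyl)methyl]oxolan-3-yl}methanol, via hemiformal 16 (not isolated), via oxocarbenium ion 17 (not isolated)
Conditions: (CH2O)n (2 equiv), CF3CO2H–H2O (5:1), 0 °C to rt; then aq. NaHCO3–MeOH
Reagents that add atoms: water, O
Why: Alcohol 14 and formaldehyde give hemiformal 16, which the acid ionises to the O-methylene oxocarbenium ion 17; the styrene carbon attached to C3 bonds to the cationic carbon while water adds to the benzylic carbon, so O1–C5, C5–C4 and the carbinol C–O bond are made in one flask. The closest known reaction type is the Prins cyclisation of 4-arylbut-3-en-1-ols with aldehydes, which closes an oxolane and ends at the benzylic carbon, combined with hydroxyl termination as in Prins reactions run in aqueous acid. The ring closes 5-exo-trig with respect to the alkene (endo with respect to the C=O+ unit), and this mode is preferred over six-ring closure or an oxonia-Cope shift because only it places the positive charge next to an aryl group. C4 is controlled by the C3 stereocentre: in the envelope transition state C3–H sits on the inside next to the alkene and the arylmethyl group points away from the styryl arm, which leads to the 3,4-trans ring. The carbinol centre is controlled by the E geometry of the alkene and anti addition, water entering opposite the new C5–C4 bond to give the (S) configuration. The step needs capture by water to be faster than rotation of the cation or its attack by C2/C6 of the other ring, and the substrate secures this through the 4-pivaloyloxy-3,5-dimethoxyphenyl group, which stabilises the cation no better than phenyl so that it is short-lived in a medium rich in water and 18 does not readily re-ionise, while the pivalate on the other ring lowers that ring's nucleophilicity.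

Step 10
Reactants: 18 (S)-[3,5-dimethoxy-4-(pivaloyloxy)phenyl]{(3R,4R)-4-[(3,5-dimethoxy-4-pivaloyloxyphenyl)methyl]oxolan-3-yl}methanol
Product: 19 4-[(S)-hydroxy{(3R,4R)-4-[(4-hydroxy-3,5-dimethoxyphenyl)methyl]oxolan-3-yl}methyl]-2,6-dimethoxyphenol (target)
Conditions: NaOMe (4 equiv), MeOH–THF (degassed), 0 °C to rt; then aq. NH4Cl
Reagents that add atoms: none
Why: Base-mediated methanolysis (transesterification) of the two aryl pivalates, with the phenoxides as leaving groups; the ring, the carbinol and the three stereocentres take no part, and working at room temperature avoids quinone methide formation from the freed 4-hydroxybenzylic alcohol.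

Compound list
1 | 4-bromo-2,6-dimethoxyphenol | COc1cc(Br)cc(OC)c1O | starting material
2 | 4-bromo-2,6-dimethoxyphenyl pivalate | COc1cc(Br)cc(OC)c1OC(=O)C(C)(C)C | intermediate
3 | but-3-enoic acid | C=CCC(=O)O | starting material
4 | (E)-4-[3,5-dimethoxy-4-(pivaloyloxy)phenyl]but-3-enoic acid | COc1cc(/C=C/CC(=O)O)cc(OC)c1OC(=O)C(C)(C)C | intermediate
5 | (R)-4-benzyloxazolidin-2-one | O=C1N[C@H](Cc2ccccc2)CO1 | starting material
6 | (E)-4-[3,5-dimethoxy-4-(pivaloyloxy)phenyl]but-3-enoic pivalic anhydride (not isolated) | COc1cc(/C=C/CC(=O)OC(=O)C(C)(C)C)cc(OC)c1OC(=O)C(C)(C)C | intermediate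
7 | (R)-4-benzyl-3-{(E)-4-[3,5-dimethoxy-4-(pivaloyloxy)phenyl]but-3-enoyl}oxazolidin-2-one | COc1cc(/C=C/CC(=O)N2[C@H](Cc3ccccc3)COC2=O)cc(OC)c1OC(=O)C(C)(C)C | intermediate
8 | syringaldehyde (4-hydroxy-3,5-dimethoxybenzaldehyde) | COc1cc(C=O)cc(OC)c1O | starting material
9 | 4-formyl-2,6-dimethoxyphenyl pivalate | COc1cc(C=O)cc(OC)c1OC(=O)C(C)(C)C | intermediate
10 | 4-(hydroxymethyl)-2,6-dimethoxyphenyl pivalate | COc1cc(CO)cc(OC)c1OC(=O)C(C)(C)C | intermediate
11 | 4-(bromomethyl)-2,6-dimethoxyphenyl pivalate | COc1cc(CBr)cc(OC)c1OC(=O)C(C)(C)C | intermediate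
12 | sodium Z(O)-dienolate of 7, E-styryl unit retained (not isolated) | COc1cc(/C=C/C=C(\[O-])N2[C@H](Cc3ccccc3)COC2=O)cc(OC)c1OC(=O)C(C)(C)C.[Na+] | intermediate
13 | (R)-4-benzyl-3-{(2R,3E)-2-[(3,5-dimethoxy-4-pivaloyloxyphenyl)methyl]-4-(3,5-dimethoxy-4-pivaloyloxyphenyl)but-3-enoyl}oxazolidin-2-one | COc1cc(C[C@H](/C=C/c2cc(OC)c(OC(=O)C(C)(C)C)c(OC)c2)C(=O)N2[C@H](Cc3ccccc3)COC2=O)cc(OC)c1OC(=O)C(C)(C)C | intermediate
14 | (R,E)-2-[(3,5-dimethoxy-4-pivaloyloxyphenyl)methyl]-4-(3,5-dimethoxy-4-pivaloyloxyphenyl)but-3-en-1-ol | COc1cc(C[C@H](/C=C/c2cc(OC)c(OC(=O)C(C)(C)C)c(OC)c2)CO)cc(OC)c1OC(=O)C(C)(C)C | intermediate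
15 | formaldehyde (charged as paraformaldehyde) | C=O | starting material
16 | hemiformal of 14, the O-(hydroxymethyl) ether of its primary alcohol (not isolated) | COc1cc(C[C@H](/C=C/c2cc(OC)c(OC(=O)C(C)(C)C)c(OC)c2)COCO)cc(OC)c1OC(=O)C(C)(C)C | intermediate
17 | O-methylene oxocarbenium ion derived from 16 (not isolated) | COc1cc(C[C@H](/C=C/c2cc(OC)c(OC(=O)C(C)(C)C)c(OC)c2)C[O+]=C)cc(OC)c1OC(=O)C(C)(C)C | intermediate
18 | (S)-[3,5-dimethoxy-4-(pivaloyloxy)phenyl]{(3R,4R)-4-[(3,5-dimethoxy-4-pivaloyloxyphenyl)methyl]oxolan-3-yl}methanol | COc1cc(C[C@H]2COC[C@@H]2[C@H](O)c2cc(OC)c(OC(=O)C(C)(C)C)c(OC)c2)cc(OC)c1OC(=O)C(C)(C)C | intermediate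
19 | 4-[(S)-hydroxy{(3R,4R)-4-[(4-hydroxy-3,5-dimethoxyphenyl)methyl]oxolan-3-yl}methyl]-2,6-dimethoxyphenol | COc1cc(C[C@H]2COC[C@@H]2[C@H](O)c2cc(OC)c(O)c(OC)c2)cc(OC)c1O | target

Total step count: 10. Longest linear sequence: 7 steps (1, 2, 3, 7, 8, 9, 10; the branch 4, 5, 6 joins at step 7 and is equally long).

Steps most likely to fail

Step 9 (key step). The process at risk is capture of the benzylic cation: if it lives long enough to rotate about the C4–carbinol bond, or if the ring closes on the other alkene face, configuration leaks at the carbinol carbon and partly at C4. Attack on the cation by C2/C6 of the neighbouring ring is the other drain; it is limited by short reaction times, and the fallback below does not repair it. The fallback takes the carbinol centre out of the cyclisation and sets it by reagent control. Setting out from 14, the ring closure is run as in step 9 without regard to the carbinol outcome. The mixture of 18 and its carbinol epimer (R)-[3,5-dimethoxy-4-(pivaloyloxy)phenyl]{(3R,4R)-4-[(3,5-dimethoxy-4-pivaloyloxyphenyl)methyl]oxolan-3-yl}methanol F1 is oxidised with Dess–Martin periodinane (NaHCO3, CH2Cl2) to the aryl ketone [3,5-dimethoxy-4-(pivaloyloxy)phenyl]{(3R,4R)-4-[(3,5-dimethoxy-4-pivaloyloxyphenyl)methyl]oxolan-3-yl}methanone F2. C4 is now α to the carbonyl, so a little DBU in toluene should equilibrate any cis material to the trans ring. Corey–Bakshi–Shibata reduction (BH3·SMe2, 1-methyl-3,3-diphenyltetrahydro-1H,3H-pyrrolo[1,2-c][1,3,2]oxazaborole as the antipode that furnishes the drawn configuration, THF, −20 °C), with the aryl group as the large substituent, should then give the (S)-carbinol and rejoin the route at 18.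

Step 7. The process at risk is the behaviour of the extended dienolate: alkylation at its γ-carbon, migration of the double bond, or proton exchange between 12 and the product that erodes the new centre. The fallback sets the stereocentre on the simpler crotonate-derived dienolate and attaches the styrene aryl group afterwards by metathesis. Setting out from 5, n-BuLi and (E)-but-2-enoyl chloride (THF, −78 °C) give (R)-4-benzyl-3-[(E)-but-2-enoyl]oxazolidin-2-one F3. Deconjugative α-alkylation (NaN(SiMe3)2, THF, −78 °C, then 11) gives (R)-4-benzyl-3-{(R)-2-[(3,5-dimethoxy-4-pivaloyloxyphenyl)methyl]but-3-enoyl}oxazolidin-2-one F4, and LiBH4 (THF, 0 °C) gives (R)-2-[(3,5-dimethoxy-4-pivaloyloxyphenyl)methyl]but-3-en-1-ol F5. Olefin cross-metathesis of F5 with an excess of 4-ethenyl-2,6-dimethoxyphenyl pivalate F6 (from 9 and Ph3P=CH2) using the second-generation Grubbs catalyst RuCl2(PCy3)(H2IMes)(=CHPh) in CH2Cl2 at 40 °C should give the E-alkene and rejoin the route at 14.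

Step 2. The process at risk is β-hydride elimination toward the carboxylate side, or re-addition of the palladium hydride, which would give alkene regio- and geometric isomers that are hard to separate from 4. The fallback makes the same alkene by carbonyl olefination. Setting out from 9, Wittig reaction with the ylide from (2-carboxyethyl)triphenylphosphonium bromide and NaN(SiMe3)2 (2 equiv, THF, −78 °C to rt) should form the but-3-enoic acid directly, a method that favours the E-alkene with aromatic aldehydes. It returns to the route at 4 and makes no compound outside the list (F0).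

Further compounds
F1 | step 9 | (R)-[3,5-dimethoxy-4-(pivaloyloxy)phenyl]{(3R,4R)-4-[(3,5-dimethoxy-4-pivaloyloxyphenyl)methyl]oxolan-3-yl}methanol | COc1cc(C[C@H]2COC[C@@H]2[C@@H](O)c2cc(OC)c(OC(=O)C(C)(C)C)c(OC)c2)cc(OC)c1OC(=O)C(C)(C)C
F2 | step 9 | [3,5-dimethoxy-4-(pivaloyloxy)phenyl]{(3R,4R)-4-[(3,5-dimethoxy-4-pivaloyloxyphenyl)methyl]oxolan-3-yl}methanone | COc1cc(C[C@H]2COC[C@@H]2C(=O)c2cc(OC)c(OC(=O)C(C)(C)C)c(OC)c2)cc(OC)c1OC(=O)C(C)(C)C
F3 | step 7 | (R)-4-benzyl-3-[(E)-but-2-enoyl]oxazolidin-2-one | C/C=C/C(=O)N1[C@H](Cc2ccccc2)COC1=O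
F4 | step 7 | (R)-4-benzyl-3-{(R)-2-[(3,5-dimethoxy-4-pivaloyloxyphenyl)methyl]but-3-enoyl}oxazolidin-2-one | COc1cc(C[C@H](C=C)C(=O)N2[C@H](Cc3ccccc3)COC2=O)cc(OC)c1OC(=O)C(C)(C)C
F5 | step 7 | (R)-2-[(3,5-dimethoxy-4-pivaloyloxyphenyl)methyl]but-3-en-1-ol | COc1cc(C[C@H](C=C)CO)cc(OC)c1OC(=O)C(C)(C)C
F6 | step 7 | 4-ethenyl-2,6-dimethoxyphenyl pivalate | COc1cc(C=C)cc(OC)c1OC(=O)C(C)(C)C
F0 | step 2 | none | none
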